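**Retrosynthetic overview**
- The strategy rests on the O1–C8a aryl ether bond of the pyranone (ring C). C8a belongs to an A ring whose other four carbons C5–C8 all carry oxygen, so this bond is cut last, to an enol of a 2-benzyloxy-1,3-diketone (13) and a C8a–Br bond. The hydroxyls at C3, C5 and C3' travel as benzyl ethers and are released in one final hydrogenolysis.
- Diketone 13 is cut at C3–C4 (aldol, then oxidation) into the B-ring α-benzyloxy ketone 10 and the fully substituted bromo aldehyde 4.
- Aldehyde 4 comes from 2,3,4-trimethoxyphenol by ortho-formylation, O-benzylation and bromination of the last ring C–H. Doing this at the aldehyde stage avoids Lewis acids near a benzyl ether and avoids brominating next to an enolisable ketone. Ketone 10 comes from 3-hydroxy-4,5-dimethoxybenzoic acid by benzylation, diazoketone formation and O–H insertion into benzyl alcohol.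
- Ring order: rings A and B are bought as benzenoid starting materials; ring C is the only ring formed, in step 9.

Key step: step 9

Remark: the target has no stereocentre, so the "single enantiomer" is the achiral compound itself; the stereocentres of 12 and 13 are transient and are erased in steps 8 and 9.

**Route**

Step 1
Reactants: 1 2,3,4-trimethoxyphenol
Product: 2 2-hydroxy-3,4,5-trimethoxybenzaldehyde
Conditions: (CH2O)n (3 equiv), MgCl2 (2 equiv), Et3N (2 equiv), THF, reflux; then 1 M HCl
Reagents that add atoms: paraformaldehyde (formaldehyde), C=O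
Why: Casnati–Skattebøl ortho-formylation: the magnesium phenoxide delivers formaldehyde to the only free ortho carbon, and a second formaldehyde oxidises the benzylic alkoxide by hydride transfer, so the salicylaldehyde should be the sole regioisomer.

Step 2
Reactants: 2 2-hydroxy-3,4,5-trimethoxybenzaldehyde
Product: 3 2-(benzyloxy)-3,4,5-trimethoxybenzaldehyde
Conditions: BnBr (1.2 equiv), K2CO3, DMF, 60 °C
Reagents that add atoms: benzyl bromide, BrCc1ccccc1
Why: Williamson etherification of the phenoxide; the aldehyde has no α-hydrogen and is inert to carbonate.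

Step 3
Reactants: 3 2-(benzyloxy)-3,4,5-trimethoxybenzaldehyde
Product: 4 2-(benzyloxy)-6-bromo-3,4,5-trimethoxybenzaldehyde
Conditions: NBS (1.05 equiv), MeCN, rt, dark
Reagents that add atoms: N-bromosuccinimide, O=C1CCC(=O)N1Br
Why: Electrophilic aromatic bromination at the only ring C–H left, which lies para to the 3-methoxy and ortho to the 5-methoxy group (the pattern of the known 2-bromination of 3,4,5-trimethoxybenzaldehyde); ionic conditions in the dark should spare the benzylic CH2.

Step 4
Reactants: 5 3-hydroxy-4,5-dimethoxybenzoic acid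
Product: 7 3-(benzyloxy)-4,5-dimethoxybenzoic acid, via benzyl 3-(benzyloxy)-4,5-dimethoxybenzoate 6 (not isolated)
Conditions: BnBr (2.3 equiv), K2CO3, DMF, 60 °C; then NaOH, MeOH/THF/H2O, 60 °C; HCl to pH 2
Reagents that add atoms: benzyl bromide, BrCc1ccccc1; sodium hydroxide, [Na+].[OH-]
Why: Double O-alkylation of phenoxide and carboxylate (Williamson), then saponification of the benzyl ester only, since the aryl benzyl ether is stable to hydroxide.

Step 5
Reactants: 7 3-(benzyloxy)-4,5-dimethoxybenzoic acid
Product: 9 1-[3-(benzyloxy)-4,5-dimethoxyphenyl]-2-diazoethan-1-one, via 3-(benzyloxy)-4,5-dimethoxybenzoyl chloride 8 (not isolated)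
Conditions: (COCl)2, cat. DMF, CH2Cl2, 0 °C → rt, evaporate; then TMSCHN2 (2 equiv), THF/MeCN, 0 °C → rt
Reagents that add atoms: trimethylsilyldiazomethane, C[Si](C)(C)C=[N+]=[N-]; oxalyl chloride, O=C(Cl)C(=O)Cl (chlorine of 8 only)
Why: Acid chloride formation followed by C-acylation of the diazoalkane with loss of the silyl group (the diazoketone stage of an Arndt–Eistert sequence), which tolerates aryl ethers.

Step 6
Reactants: 9 1-[3-(benzyloxy)-4,5-dimethoxyphenyl]-2-diazoethan-1-one
Product: 10 2-(benzyloxy)-1-[3-(benzyloxy)-4,5-dimethoxyphenyl]ethan-1-one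
Conditions: BnOH (3 equiv), Rh2(OAc)4 (1 mol%), CH2Cl2, rt, slow addition of 9
Reagents that add atoms: benzyl alcohol, OCc1ccccc1
Why: Rhodium-carbenoid O–H insertion of an α-diazo aryl ketone into an alcohol; the excess alcohol should outcompete carbenoid side reactions.

Step 7
Reactants: 10 2-(benzyloxy)-1-[3-(benzyloxy)-4,5-dimethoxyphenyl]ethan-1-one; 4 2-(benzyloxy)-6-bromo-3,4,5-trimethoxybenzaldehyde
Product: 12 2-(benzyloxy)-3-[2-(benzyloxy)-6-bromo-3,4,5-trimethoxyphenyl]-1-[3-(benzyloxy)-4,5-dimethoxyphenyl]-3-hydroxypropan-1-one (racemic syn/anti mixture), via lithium enolate of the B-ring ketone 11 (not isolated)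
Conditions: LiHMDS (1.1 equiv), THF, −78 °C; then 4, −78 °C; AcOH quench at −78 °C
Reagents that add atoms: lithium hexamethyldisilazide, [Li+].C[Si](C)(C)[N-][Si](C)(C)C (lithium of 11 only)
Why: Directed aldol addition of a preformed lithium enolate (one enolisable site only) to a non-enolisable aldehyde; the two new stereocentres are expected as a diastereomer mixture and need no control, because both become sp2 carbons in steps 8 and 9.

Step 8
Reactants: 12 the aldol adduct
Product: 13 2-(benzyloxy)-1-[2-(benzyloxy)-6-bromo-3,4,5-trimethoxyphenyl]-3-[3-(benzyloxy)-4,5-dimethoxyphenyl]propane-1,3-dione (racemic, enolisable)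
Conditions: Dess–Martin periodinane (1.5 equiv), CH2Cl2, 0 °C → rt
Reagents that add atoms: none
Why: Dess–Martin oxidation of a β-hydroxy ketone to the 1,3-diketone under near-neutral conditions, which should avoid retro-aldol cleavage and leave the aryl bromide and benzyl ethers untouched.

Step 9
Reactants: 13 the 2-benzyloxy-1,3-diketone
Product: 14 3,5-bis(benzyloxy)-2-[3-(benzyloxy)-4,5-dimethoxyphenyl]-6,7,8-trimethoxy-4H-chromen-4-one
Conditions: CuI (10 mol%), 1,10-phenanthroline (20 mol%), Cs2CO3 (2 equiv), dry DMF, 100 °C, Ar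
Reagents that add atoms: none
Why: Cs2CO3 removes the acidic C–H between the two carbonyls of 13 to give the chelating enolate, which binds Cu(I)–phenanthroline; the metal, held next to the A-ring carbonyl, inserts into the ortho C8a–Br bond, and C–O reductive elimination from the seven-membered aryl–copper(III) enolate forms O1–C8a. The closest known reaction is the copper-catalysed intramolecular Ullmann O-arylation of 1-(2-haloaryl)-1,3-diketones to chromones and flavones, here with a 2-alkoxy substituent that becomes the 3-benzyloxy group. The pyranone closes in a formal 6-exo-trig mode, the enol oxygen of the B-ring ketone attacking C8a while bromide leaves from outside the new ring. No stereocentre is created, and the racemic sp3 centre of 13 becomes the sp2 carbon C3. The step needs O- over C-arylation and the B-ring enol oxygen over the A-ring one, and ring size secures both, since attack through carbon or through the other oxygen would close a four-membered ring. It also needs coupling to outrun retro-Claisen cleavage, which the dry, non-nucleophilic carbonate and the carbonyl-assisted copper insertion are meant to ensure.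

Step 10
Reactants: 14 the tri-O-benzyl flavonol
Product: 15 3,5-dihydroxy-2-(3-hydroxy-4,5-dimethoxyphenyl)-6,7,8-trimethoxy-4H-chromen-4-one (3-demethyldigicitrin)
Conditions: H2 (1 atm), 10% Pd/C, EtOAc/MeOH, rt
Reagents that add atoms: none
Why: Palladium-catalysed hydrogenolysis of the three benzylic C–O bonds; the chromone C2=C3 bond and the aryl methyl ethers should be inert at 1 atm and rt, and no halogen remains to be reduced.

**Compound list**
1 | 2,3,4-trimethoxyphenol | COc1ccc(O)c(OC)c1OC | starting material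
2 | 2-hydroxy-3,4,5-trimethoxybenzaldehyde | COc1cc(C=O)c(O)c(OC)c1OC | intermediate
3 | 2-(benzyloxy)-3,4,5-trimethoxybenzaldehyde | COc1cc(C=O)c(OCc2ccccc2)c(OC)c1OC | intermediate
4 | 2-(benzyloxy)-6-bromo-3,4,5-trimethoxybenzaldehyde | COc1c(Br)c(C=O)c(OCc2ccccc2)c(OC)c1OC | intermediate
5 | 3-hydroxy-4,5-dimethoxybenzoic acid | COc1cc(C(=O)O)cc(O)c1OC | starting material
6 | benzyl 3-(benzyloxy)-4,5-dimethoxybenzoate | COc1cc(C(=O)OCc2ccccc2)cc(OCc2ccccc2)c1OC | intermediate (not isolated)
7 | 3-(benzyloxy)-4,5-dimethoxybenzoic acid | COc1cc(C(=O)O)cc(OCc2ccccc2)c1OC | intermediate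
8 | 3-(benzyloxy)-4,5-dimethoxybenzoyl chloride | COc1cc(C(=O)Cl)cc(OCc2ccccc2)c1OC | intermediate (not isolated)
9 | 1-[3-(benzyloxy)-4,5-dimethoxyphenyl]-2-diazoethan-1-one | COc1cc(C(=O)C=[N+]=[N-])cc(OCc2ccccc2)c1OC | intermediate
10 | 2-(benzyloxy)-1-[3-(benzyloxy)-4,5-dimethoxyphenyl]ethan-1-one | COc1cc(C(=O)COCc2ccccc2)cc(OCc2ccccc2)c1OC | intermediate
11 | lithium (Z)-2-(benzyloxy)-1-[3-(benzyloxy)-4,5-dimethoxyphenyl]ethen-1-olate (chelated enolate of 10) | [Li+].[O-]/C(=C\OCc1ccccc1)c1cc(OC)c(OC)c(OCc2ccccc2)c1 | intermediate (not isolated)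
12 | 2-(benzyloxy)-3-[2-(benzyloxy)-6-bromo-3,4,5-trimethoxyphenyl]-1-[3-(benzyloxy)-4,5-dimethoxyphenyl]-3-hydroxypropan-1-one (racemic diastereomer mixture) | COc1cc(C(=O)C(OCc2ccccc2)C(O)c2c(Br)c(OC)c(OC)c(OC)c2OCc2ccccc2)cc(OCc2ccccc2)c1OC | intermediate
13 | 2-(benzyloxy)-1-[2-(benzyloxy)-6-bromo-3,4,5-trimethoxyphenyl]-3-[3-(benzyloxy)-4,5-dimethoxyphenyl]propane-1,3-dione (racemic, enolisable) | COc1cc(C(=O)C(OCc2ccccc2)C(=O)c2c(Br)c(OC)c(OC)c(OC)c2OCc2ccccc2)cc(OCc2ccccc2)c1OC | intermediate
14 | 3,5-bis(benzyloxy)-2-[3-(benzyloxy)-4,5-dimethoxyphenyl]-6,7,8-trimethoxy-4H-chromen-4-one | COc1cc(-c2oc3c(OC)c(OC)c(OC)c(OCc4ccccc4)c3c(=O)c2OCc2ccccc2)cc(OCc2ccccc2)c1OC | intermediate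
15 | 3,5-dihydroxy-2-(3-hydroxy-4,5-dimethoxyphenyl)-6,7,8-trimethoxy-4H-chromen-4-one (3-demethyldigicitrin) | COc1cc(-c2oc3c(OC)c(OC)c(OC)c(O)c3c(=O)c2O)cc(O)c1OC | target

**Step count**
Total steps: 10. Longest linear sequence: 7 steps (1 → 2 → 3 → 7 → 8 → 9 → 10; the B-ring branch 4 → 5 → 6 → 7 → 8 → 9 → 10 is equally long).

**Steps most likely to fail**

Step 9. Copper insertion into the di-ortho-substituted, electron-rich C8a–Br bond may be slow, so that base-induced retro-Claisen cleavage of the diketone or protodebromination overtakes ring closure. The fallback rebuilds the precursor with a C–I bond, so that closure can run at a temperature where the diketone survives. It sets out from 3: iodination with I2/AgOCOCF3 in CH2Cl2 should give 2-(benzyloxy)-6-iodo-3,4,5-trimethoxybenzaldehyde F1. Aldol addition of enolate 11 as in step 7 should give 2-(benzyloxy)-3-[2-(benzyloxy)-6-iodo-3,4,5-trimethoxyphenyl]-1-[3-(benzyloxy)-4,5-dimethoxyphenyl]-3-hydroxypropan-1-one F2. Dess–Martin oxidation should give 2-(benzyloxy)-1-[2-(benzyloxy)-6-iodo-3,4,5-trimethoxyphenyl]-3-[3-(benzyloxy)-4,5-dimethoxyphenyl]propane-1,3-dione F3. This is then closed with CuI/1,10-phenanthroline/Cs2CO3 in DMF at about 60 °C, and the route is rejoined at 14.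

Step 7. Addition of the enolate to the 2,6-disubstituted aldehyde may be slow, and the adduct may revert by retro-aldol before the quench. The fallback replaces aldol plus oxidation by a Claisen-type C-acylation and sets out from 4. Pinnick oxidation (NaClO2, NaH2PO4, 2-methyl-2-butene, t-BuOH/H2O) should give 2-(benzyloxy)-6-bromo-3,4,5-trimethoxybenzoic acid F4. Oxalyl chloride with catalytic DMF converts it into 2-(benzyloxy)-6-bromo-3,4,5-trimethoxybenzoyl chloride F5. Soft-enolisation C-acylation of ketone 10 with this chloride (MgBr2·OEt2, i-Pr2NEt, CH2Cl2) should give the diketone directly; the route is rejoined at 13 and steps 7 and 8 are both bypassed.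

Step 6. The rhodium carbenoid may be diverted from O–H insertion into Wolff rearrangement or addition to an arene ring. The fallback avoids diazo chemistry and sets out from acid chloride 8 (from 7 as in the first half of step 5). Acylation of the lithium enolate of tert-butyl 2-(benzyloxy)acetate (LiHMDS, 2 equiv, THF, −78 °C) should give tert-butyl 2-(benzyloxy)-3-[3-(benzyloxy)-4,5-dimethoxyphenyl]-3-oxopropanoate F6. TFA in CH2Cl2 cleaves the tert-butyl ester to 2-(benzyloxy)-3-[3-(benzyloxy)-4,5-dimethoxyphenyl]-3-oxopropanoic acid F7, which should decarboxylate on warming in toluene. The route is rejoined at 10.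

Further compounds
F1 | step 9 | 2-(benzyloxy)-6-iodo-3,4,5-trimethoxybenzaldehyde | COc1c(I)c(C=O)c(OCc2ccccc2)c(OC)c1OC
F2 | step 9 | 2-(benzyloxy)-3-[2-(benzyloxy)-6-iodo-3,4,5-trimethoxyphenyl]-1-[3-(benzyloxy)-4,5-dimethoxyphenyl]-3-hydroxypropan-1-one | COc1cc(C(=O)C(OCc2ccccc2)C(O)c2c(I)c(OC)c(OC)c(OC)c2OCc2ccccc2)cc(OCc2ccccc2)c1OC
F3 | step 9 | 2-(benzyloxy)-1-[2-(benzyloxy)-6-iodo-3,4,5-trimethoxyphenyl]-3-[3-(benzyloxy)-4,5-dimethoxyphenyl]propane-1,3-dione | COc1cc(C(=O)C(OCc2ccccc2)C(=O)c2c(I)c(OC)c(OC)c(OC)c2OCc2ccccc2)cc(OCc2ccccc2)c1OC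
F4 | step 7 | 2-(benzyloxy)-6-bromo-3,4,5-trimethoxybenzoic acid | COc1c(Br)c(C(=O)O)c(OCc2ccccc2)c(OC)c1OC
F5 | step 7 | 2-(benzyloxy)-6-bromo-3,4,5-trimethoxybenzoyl chloride | COc1c(Br)c(C(=O)Cl)c(OCc2ccccc2)c(OC)c1OC
F6 | step 6 | tert-butyl 2-(benzyloxy)-3-[3-(benzyloxy)-4,5-dimethoxyphenyl]-3-oxopropanoate | COc1cc(C(=O)C(OCc2ccccc2)C(=O)OC(C)(C)C)cc(OCc2ccccc2)c1OC
F7 | step 6 | 2-(benzyloxy)-3-[3-(benzyloxy)-4,5-dimethoxyphenyl]-3-oxopropanoic acid | COc1cc(C(=O)C(OCc2ccccc2)C(=O)O)cc(OCc2ccccc2)c1OC
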